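Answer 4 questions on 3 flasks.

| setting | dawn | spring | dusk |
|---|---|---|---|
| free monomer | 11 mM | 11 mM (fed, over 25.0 min) | 11 mM |
| initiator | 55 µM | 55 µM | 55 µM |
| remark | a single well-mixed tank run continuously and read at steady state, 25 min in it on average | a stirred flask in which free monomer is dosed at a steady rate over 25.0 min without added volume, worked up at 25 min | a closed flask charged with all of it at once and left for 25 min |
| time |  | 25 min | 25 min |

* the set-up with the highest amount of monomer in chains at the outlet or at the end, in percent of the free monomer put in ("none" if the first two lie within 2 percentage points) (dawn / spring / dusk / none)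
* amount of monomer in chains at the outlet or at the end, in percent of the free monomer put in, dawn
* amount of monomer in chains at the outlet or at the end, in percent of the free monomer put in, spring
* amount of monomer in chains at the outlet or at the end, in percent of the free monomer put in, dusk

- a species is counted by the free monomer in it: one homo dimer counts as two
- two of one species on the left: rate k times its square, two consumed each time
- the stated concentrations are those of everything mixed, before any reaction; amounts are the same in each set-up
- the feed brings no volume worth counting
- run time (spring): 25 min

    initiator → 2 initiating radical (k1 = 2.5 × 10⁻⁵ s⁻¹)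
    free monomer + initiating radical → growing radical + monomer in chains (k2 = 4.2 × 10⁶ M⁻¹ s⁻¹)
    free monomer + growing radical → monomer in chains + growing radical, rate k3*[growing radical]*[free monomer] (k3 = 1.9 × 10⁵ M⁻¹ s⁻¹)
    2 growing radical → dead chain (k4 = 1.8 × 10⁸ M⁻¹ s⁻¹)
    free monomer → decomposition product (k5 = 4.9 × 10⁻⁷ s⁻¹)
    2 free monomer → homo dimer (k6 = 0.0058 M⁻¹ s⁻¹)

Reckon by hand first, and order the clocks from fastest to slowest.

1. Take the initiating radical. At the full charge it meets free monomer within about 2.16 × 10⁻⁵ s and becomes a growing radical.
2. Balance the growing radical. Each initiator gives a pair of radicals, and each termination removes a pair. The level is therefore the square root of k1 × initiator / k4, or 2.76 nM. It settles in about 1.01 s, well inside the run.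
3. Let free monomer fall. At that level, propagation is pseudo-first-order at 5.25 × 10⁻⁴ s⁻¹. Multiply by the 25 min in the vessel to get 0.788: the chain dose, propagation rate times time.
4. Weigh the homo dimer. At full charge, the first half-life of free monomer by this step alone is 131 min, longer than the propagation time of 31.7 min. The selectivity factor, dimer use over chain use at full charge, is 0.243.
5. Set aside two longer clocks. Initiator has a half-life of 7.7 h by its own step, and free monomer one of 390 h by decomposition alone, both far beyond the run.
6. Join the ends for the closed flask dusk. Without homo dimer, the fraction reacted is c = 1 − exp(−dose) = 54.5 %. With the selectivity factor s, chains take ln(1 + s·c)/s = 51.2 %.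
7. Balance the tank dawn at steady state, with the same two numbers. Its chains come to 41.7 %.
8. Reckon the dosed flask spring without homo dimer: 1 − c/dose = 30.8 %.

My order is dusk, dawn, spring.

The forecast names dusk, with 41.2 % for dawn, 30 % for spring and 50.9 % for dusk. Its spring lies below my figure. Its grounds: “the dosed flask is last because late-fed monomer has little time to react and much of it is still free at work-up”.

The simulation names dusk, with 41.2 % for dawn, 29.9 % for spring and 50.9 % for dusk. Read later, at 250 min, the order of two flasks turns: spring holds 91.3 % in chains and dusk 89.3 %. Now use the chain dose on the neighbour of dusk charged with 0.014 mM of initiator. Its dose is 0.397 and its selectivity factor 0.482, so step 6 gives 30.4 %. Simulated, that neighbour ends with 30.2 % in chains.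

The numbers of this flask are invented; what happens was integrated by code.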